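## The problem

The target is a 2,3,5-trisubstituted oxane (O1, C2–C6). C2 carries a 4-hydroxyphenyl group, C3 an (E)-3-(4-hydroxyphenyl)prop-2-enyl chain and C5 an exocyclic aryl carbinol, with all three ring substituents on one face. Four stereocentres have to be set: C2 (R), C3 (S), C5 (R) and the carbinol carbon (R). C5 and the carbinol carbon are neighbours of open-chain origin and can be made together by an aldol reaction; once in place they are the only source of control for C2 and C3. The all-cis pattern is not the relaxed one, because a cis C2/C3 pair forces one group axial while C3 and C5 sit equatorial, so neither equilibration nor a plain chair ring closure can be trusted. Both benzylic C–O bonds (C2–O1 and the carbinol C–O) stand para to a phenolic oxygen: they ionise with acid and, as phenolates, can open through quinone methides. The styrene double bond excludes hydrogenolysis at the end. The three phenols therefore need one protecting group that survives amide bases, Lewis acids, hydrides and organometallics and leaves under buffered fluoride. The enabling feature is that the CH2 carbon on C3 and the carbinol oxygen on the C5 arm are 1,5-related across C4 and cis. Raised to a carbonyl, that carbon closes a δ-lactone (C=O, O, carbinol C, C5, C4, C3); lactone and oxane together form a 3,7-dioxabicyclo[3.3.1]nonan-2-one with both aryl groups equatorial. In it C3 is a lactone α-carbon (nucleophile) and C2 an acetal-level carbon on O1 (electrophile).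

## Retrosynthesis

**23 to 22.** Only O–Si bonds are cut. The free target tolerates neither acid nor hydrogen, so the last step is a single buffered fluoride treatment of 22, which carries three triisopropylsilyl aryl ethers and one triethylsilyl ether on the carbinol.

**22 to 18 and 19.** The C(sp3)–C(sp2) bond between the CH2 on C3 and the alkene is cut. Cutting the alkene itself would first require a one-carbon homologation of the C3 arm to an aldehyde, and a metathesis route would need an allyl group that is no easier to install. The chosen cut gives a primary iodide 18 and an (E)-alkenyl iodide 19, whose geometry comes from one olefination of aldehyde 2. The forward coupling must keep that geometry and beat elimination at a β-branched iodide; a copper-catalysed reaction of the alkenylmagnesium reagent 21 (from 19 through 20) is asked to do this.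

**18 to 17, 16 and 15.** No skeletal bond is cut. The iodide carbon is traced back to a primary alcohol (17 from 16), and the primary alcohol and the carbinol oxygen of 16 are joined as the ester 15. This turns a flexible oxane with two arms into a rigid bicycle. Forward, hydride must open the lactone without touching the benzylic C–O bonds, the primary hydroxyl must be iodinated in preference to the benzylic one, and the carbinol is then capped so that it cannot act as an internal nucleophile.

**15 to 12.** The C1–C8 bond of 15 (C2–C3 of the oxane) is cut. Among the ring bonds this is the only one whose ends are a lactone α-carbon and a carbon at the aldehyde oxidation level on oxygen, so both reactive partners are easy to generate: the silyl ketene acetal 13 and the oxocarbenium ion 14. The cut removes one ring and two stereocentres and leaves a monocyclic lactone 12 with only the two aldol-derived centres. Forward, the ring closure must be intramolecular and must place the new aryl group equatorial on the bicycle.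

**12 to 10 and 11.** One acetal C–O bond is cut, giving the hydroxymethyl lactone 10 and the dimethyl acetal 11 of aldehyde 2. The acetal carbon of 12 is a mixture, which is harmless because it becomes planar in 14.

**10 to 9 and 7.** The CH2OH of 10 is traced to the carboxylic acid 9, and the lactone C–O and the carboxyl group to the aldol adduct 7 through the hydroxy acid 8. Direct hydride cleavage of the imide beside a δ-lactone is avoided. It would liberate a primary alkoxide 1,5 to the lactone carbonyl, and acyl transfer to that oxygen would place the lactone on the wrong hydroxyl. Hydrolysis to 8 followed by lactonisation is unambiguous, since only the benzylic hydroxyl exists at that stage. Borane then reduces the acid of 9 through neutral borate esters and leaves the lactone alone. Triisopropylsilyl is chosen for the phenols because it must survive this hydroperoxide step.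

**7 to 5 and 2.** The bond between C5 and the carbinol carbon is cut in the aldol sense. An auxiliary-controlled anti-aldol sets both centres in one step from the glutaric half-ester imide 5 and aldehyde 2.

**5, 2, 11 and 19 to purchased materials.** Imide 5 comes from oxazolidinone 3 and acid chloride 4. Aldehyde 2, made from 4-hydroxybenzaldehyde 1, supplies all three aryl rings: directly in the aldol, as 11 for C2, and as 19 for the styryl end.

## Roads not taken

**Alternative 1:** Both C2–C3 and the C5–carbinol bond are cut as aldol bonds, leading to the glutaryl bis-imide A1 and two molecules of aldehyde 2. Forward, double soft enolisation (MgCl2, Et3N, Me3SiCl) and two anti-aldol additions would give the twofold-symmetric bis-adduct A2; no ring forms.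
- Merits: all four stereocentres are set in one operation under auxiliary control, with no reliance on a substrate-controlled cyclisation, and the symmetry makes the two ends equivalent. In stereochemical security and in step count to the full stereotetrad this road is better than the chosen one.
- Weak points: after reduction of both imides, two primary and two benzylic hydroxyls must be sorted. One benzylic oxygen has to displace an activated primary carbon to close O1–C6, while the competing primary-to-primary closure gives a 3,5-disubstituted oxane and acid invites benzylic ionisation. The second enolisation must also occur on a chain that already carries a silyloxy-benzyl branch.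
- Comparison: the chosen plan sets against it a precursor in which every oxygen is already told apart (O1 as acetal, the carbinol oxygen inside the lactone, the C3 arm as carbonyl). The price is that C2 and C3 depend on a ring closure untested in this bicyclic setting.

**Alternative 2:** C2–C3 and O1–C6 are cut in a hetero-Diels–Alder sense, giving aldehyde 2 and the 1-methoxy-3-silyloxy diene A3. Forward, the cycloaddition would be catalysed by the CrCl complex of the tridentate Schiff base from cis-1-amino-2-indanol and 3-(1-adamantyl)-5-methylsalicylaldehyde (trivalent chromium), and acidic work-up would give the cis-dihydropyranone A4.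
- Merits: catalytic and enantioselective without an auxiliary, convergent, and the cis C2/C3 pair comes from the endo transition state. Its side chain ends in an oxygenated two-carbon arm, so the styrene could be made by an olefination, which is probably more dependable than the alkyl–alkenyl coupling of the chosen plan.
- Weak points: aromatic aldehydes and fully substituted dienes are the least reactive partners for this catalyst class. The C4 ketone is not in the target and must be removed, and C3 is epimerisable next to it. C5 has to be set by reduction of the enone, and the carbinol centre by aryl addition to an exocyclic aldehyde with no strong bias.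
- Comparison: the chosen plan has no surplus functionality to delete and fixes the carbinol centre at the outset.

**Alternative 3:** O1–C6 is cut, leading to the furyl carbinol A5. Forward, oxidation of the furan (N-bromosuccinimide, NaHCO3, aqueous THF) and rearrangement would give the pyranone hemiacetal A6.
- Merits: cheap materials, an easy ring synthesis with handles at C3, C5 and C6, and no stoichiometric auxiliary; on cost and scalability it is ahead.
- Weak points: C2 in A6 is benzylic and α to the ketone, so its configuration is at risk. The electron-rich silyloxyaryl ring competes for the brominating agent. The all-cis hydrogenation has to set C3 and C5 from C2 alone across two alkenes while sparing the benzylic C2–O1 bond, and must precede introduction of the styrene. The carbinol centre again comes from a late, weakly controlled aryl addition, and A5 itself must be obtained enantioenriched.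
- Comparison: the chosen plan sets against it covalent control of every stereocentre, at the cost of an auxiliary and a longer sequence.

Key step: step 8

Abbreviation used in names: ArSi = 4-(triisopropylsilyloxy)phenyl.

Remark on the chemistry: the MgCl2-catalysed anti-aldol is taken to follow the chelated (Z)-enolate model known for N-acyl-4-benzyloxazolidinones, so the (R)-auxiliary is the one that leads to the (4S,5R) adduct 7.

Remark on the chemistry: methyl 5-chloro-5-oxopentanoate 4, the half-ester chloride of glutaric acid, is taken as a purchased material.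

## Route

Step 1
Reactants: 1 4-hydroxybenzaldehyde
Product: 2 4-(triisopropylsilyloxy)benzaldehyde
Conditions: i-Pr3SiCl, imidazole, DMF, rt
Reagents that add atoms: chlorotri(propan-2-yl)silane, CC(C)[Si](Cl)(C(C)C)C(C)C
Why: Standard silylation of a phenol; the bulky silyl ether is chosen because it should resist hydroperoxide, amide base, hydride and organomagnesium reagents and still leave with fluoride.

Step 2
Reactants: 3 (4R)-4-benzyl-1,3-oxazolidin-2-one; 4 methyl 5-chloro-5-oxopentanoate
Product: 5 methyl 5-[(4R)-4-benzyl-2-oxo-1,3-oxazolidin-3-yl]-5-oxopentanoate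
Conditions: Et3N, DMAP (cat.), CH2Cl2, 0 °C to rt
Reagents that add atoms: none
Why: N-Acylation of the oxazolidinone by the acid chloride under nucleophilic catalysis; the methyl ester is far less electrophilic and should stay intact.

Step 3
Reactants: 5 methyl 5-[(4R)-4-benzyl-2-oxo-1,3-oxazolidin-3-yl]-5-oxopentanoate; 2 4-(triisopropylsilyloxy)benzaldehyde
Product: 7 methyl (4S,5R)-4-{[(4R)-4-benzyl-2-oxo-1,3-oxazolidin-3-yl]carbonyl}-5-hydroxy-5-ArSi-pentanoate, via trimethylsilyl ether 6 (not isolated)
Conditions: MgCl2 (0.2 equiv), Et3N, Me3SiCl, EtOAc, 23 °C; then PPTS, MeOH, 0 °C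
Reagents that add atoms: none
Why: MgCl2-catalysed anti-aldol reaction of an N-acyloxazolidinone with a non-enolisable aromatic aldehyde: soft enolisation gives the magnesium-chelated (Z)-enolate, which adds on the face away from the benzyl group, and silylation of the aldolate as 6 makes the addition irreversible. The (R)-auxiliary should set both new centres (4S,5R), which become C5 and the carbinol carbon of the target; mild methanolysis removes the silyl group without ionising the benzylic position.

Step 4
Reactants: 7 methyl (4S,5R)-4-{[(4R)-4-benzyl-2-oxo-1,3-oxazolidin-3-yl]carbonyl}-5-hydroxy-5-ArSi-pentanoate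
Product: 9 (2R,3S)-6-oxo-2-ArSi-oxane-3-carboxylic acid, via hydroxy acid 8 (not isolated)
Conditions: LiOH, H2O2, THF/H2O, 0 °C; Na2SO3; 1 M HCl to pH 3; then PPTS (cat.), PhMe, 60 °C
Reagents that add atoms: hydrogen peroxide, OO
Why: Hydroperoxide cleavage of the exocyclic imide carbonyl frees the auxiliary 3 and gives the β-hydroxy acid 8, whose benzylic hydroxyl closes onto the δ-ester with loss of methanol (δ-lactonisation). Only this hydroxyl is present, so the lactone can form on one oxygen alone, and any ester hydrolysed on the way leads to the same lactone; the acyl-oxygen pathway keeps both stereocentres.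

Step 5
Reactants: 9 (2R,3S)-6-oxo-2-ArSi-oxane-3-carboxylic acid
Product: 10 (5R,6R)-5-(hydroxymethyl)-6-ArSi-oxan-2-one
Conditions: BH3·SMe2, THF, 0 °C to rt; MeOH
Reagents that add atoms: none
Why: Borane reduces a carboxylic acid much faster than a lactone, and the alcohol is held as a neutral borate ester until the methanol quench, so no alkoxide is present that could transfer the lactone to the primary oxygen. The product is used at once.

Step 6
Reactants: 2 4-(triisopropylsilyloxy)benzaldehyde
Product: 11 [4-(dimethoxymethyl)phenoxy]triisopropylsilane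
Conditions: HC(OMe)3, MeOH, PPTS (cat.), rt; Et3N
Reagents that add atoms: trimethyl orthoformate, COC(OC)OC; methanol, CO
Why: Acid-catalysed acetalisation of an electron-rich aromatic aldehyde, driven by the orthoformate as water scavenger; the aryl silyl ether is stable to weak acid.

Step 7
Reactants: 10 (5R,6R)-5-(hydroxymethyl)-6-ArSi-oxan-2-one; 11 [4-(dimethoxymethyl)phenoxy]triisopropylsilane
Product: 12 (5R,6R)-5-{[methoxy(ArSi)methoxy]methyl}-6-ArSi-oxan-2-one (both acetal epimers)
Conditions: 11 (5 equiv), PPTS (cat.), CH2Cl2, 5 Å sieves, rt; Et3N; Et3N-treated silica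
Reagents that add atoms: none
Why: Transacetalisation: the very easily ionised dimethyl acetal exchanges one methoxy group for the primary alcohol under a weak acid, and a large excess of 11 with removal of methanol favours the mixed acetal over the bis-alkoxy acetal. The carbinol oxygen is locked in the lactone, so no cyclic arylidene acetal can form.

Step 8
Reactants: 12 (5R,6R)-5-{[methoxy(ArSi)methoxy]methyl}-6-ArSi-oxan-2-one
Product: 15 (1S,4R,5R,8R)-4,8-bis(ArSi)-3,7-dioxabicyclo[3.3.1]nonan-2-one, via silyl ketene acetal 13 (not isolated), via oxocarbenium triflate 14 (not isolated)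
Conditions: LiN(i-Pr)2, Me3SiCl (internal quench), THF, −78 °C; solvent exchange to CH2Cl2 (0.01 M); Me3SiOTf (0.2 equiv), 2,6-di-tert-butyl-4-methylpyridine, −78 to −40 °C
Reagents that add atoms: none
Why: Internal-quench enolisation turns the lactone into its cyclic O-silyl ketene acetal 13; in CH2Cl2 catalytic Me3SiOTf then removes methoxide from either acetal epimer as Me3SiOMe and leaves the (E)-aryl oxocarbenium ion 14 on the CH2O arm. The ketene acetal carbon adds to the oxocarbenium carbon and silyl transfer to triflate regenerates the catalyst; this is the intramolecular form of the Me3SiOTf-catalysed Mukaiyama-type addition of silyl ketene acetals to acetals. The oxane ring closes in a 6-(enolexo)-endo-trig mode through a chair, and the lactone already present makes the product a 3,7-dioxabicyclo[3.3.1]nonan-2-one. The new centre at the lactone α-carbon (C1 of 15, C3 of the target) is fixed by the tether: the arm is axial on the lactone because the cis aryl group takes the equatorial site, so only the face that carries the arm can be reached. The new benzylic centre (C8 of 15, C2 of the target) is set by the (E)-geometry of the oxocarbenium ion and the chair, which place the aryl group equatorial on the forming ring and therefore cis to the lactone carbon. The step needs ring closure to win over intermolecular addition, which the 1,3-diaxial proximity of nucleophile and arm and high dilution should secure. It also needs ionisation to lead to the cyclisable cation, which holds because loss of the other alkoxy group is reversible and unproductive. Both aryl groups are equatorial in 15, so any reversible benzylic ionisation under the Lewis acid would drain to the same isomer.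

Step 9
Reactants: 15 (1S,4R,5R,8R)-4,8-bis(ArSi)-3,7-dioxabicyclo[3.3.1]nonan-2-one
Product: 16 (R)-[(3R,5R,6R)-5-(hydroxymethyl)-6-ArSi-oxan-3-yl](ArSi)methanol
Conditions: LiBH4, THF, 0 °C to rt
Reagents that add atoms: none
Why: Hydride reduction of a lactone to the diol; LiBH4 is mild enough to spare the aryl silyl ethers and the benzylic C–O bonds, and no stereocentre is touched because the α-carbon never becomes an enolate.

Step 10
Reactants: 16 (R)-[(3R,5R,6R)-5-(hydroxymethyl)-6-ArSi-oxan-3-yl](ArSi)methanol
Product: 17 (R)-[(3R,5S,6R)-5-(iodomethyl)-6-ArSi-oxan-3-yl](ArSi)methanol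
Conditions: I2, PPh3, imidazole, THF, 0 °C
Reagents that add atoms: iodine, II
Why: Appel-type iodination through the alkoxyphosphonium ion; with a slight excess of reagent at low temperature the unhindered primary hydroxyl should react well before the secondary benzylic one, and iodide displaces at the primary carbon in an SN2 step.

Step 11
Reactants: 17 (R)-[(3R,5S,6R)-5-(iodomethyl)-6-ArSi-oxan-3-yl](ArSi)methanol
Product: 18 triethyl{(R)-[(3R,5S,6R)-5-(iodomethyl)-6-ArSi-oxan-3-yl](ArSi)methoxy}silane
Conditions: Et3SiOTf, 2,6-lutidine, CH2Cl2, −78 °C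
Reagents that add atoms: triethylsilyl trifluoromethanesulfonate, CC[Si](CC)(CC)OS(=O)(=O)C(F)(F)F
Why: Silylation of a secondary alcohol with a silyl triflate and a hindered base; capping the carbinol prevents it from closing onto the iodide as a magnesium alkoxide in the next step and from consuming the organometallic reagent.

Step 12
Reactants: 2 4-(triisopropylsilyloxy)benzaldehyde
Product: 19 {4-[(E)-2-iodoethenyl]phenoxy}triisopropylsilane
Conditions: CHI3, CrCl2, THF, 0 °C to rt
Reagents that add atoms: iodoform, IC(I)I
Why: Takai iodo-olefination: the geminal dichromium species from iodoform and CrCl2 (divalent chromium) adds to the aldehyde and eliminates anti, which gives (E)-alkenyl iodides from aromatic aldehydes with high selectivity.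

Step 13
Reactants: 19 {4-[(E)-2-iodoethenyl]phenoxy}triisopropylsilane; 18 triethyl{(R)-[(3R,5S,6R)-5-(iodomethyl)-6-ArSi-oxan-3-yl](ArSi)methoxy}silane
Product: 22 triethyl{(R)-[(3R,5S,6R)-6-ArSi-5-[(E)-3-ArSi-prop-2-en-1-yl]oxan-3-yl](ArSi)methoxy}silane, via alkenyllithium 20 (not isolated), via alkenylmagnesium bromide 21 (not isolated)
Conditions: 19, t-BuLi (2 equiv), Et2O, −78 °C; MgBr2·OEt2, −78 to 0 °C; then 18, CuI (10 mol %), THF, −30 to 0 °C
Reagents that add atoms: none
Why: Iodine–lithium exchange and transmetalation to magnesium both proceed with retention of alkene geometry, and the copper-catalysed cross-coupling of a Grignard reagent with a primary alkyl iodide then forms the C(sp3)–C(sp2) bond without touching the geometry. The silyl ethers and the oxane are inert to the organocopper intermediate at this temperature.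

Step 14
Reactants: 22 triethyl{(R)-[(3R,5S,6R)-6-ArSi-5-[(E)-3-ArSi-prop-2-en-1-yl]oxan-3-yl](ArSi)methoxy}silane
Product: 23 4-[(1E)-3-{(2R,3S,5R)-5-[(R)-hydroxy(4-hydroxyphenyl)methyl]-2-(4-hydroxyphenyl)oxan-3-yl}prop-1-en-1-yl]phenol
Conditions: Bu4NF, AcOH, THF, 0 °C to rt
Reagents that add atoms: none
Why: Fluoride cleaves the three aryl silyl ethers and the alkyl silyl ether in one operation; buffering with acetic acid keeps the phenols protonated so that neither benzylic C–O bond can open through a quinone methide.

## Compound list

1 | 4-hydroxybenzaldehyde | O=Cc1ccc(O)cc1 | starting material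
2 | 4-(triisopropylsilyloxy)benzaldehyde | O=Cc1ccc(O[Si](C(C)C)(C(C)C)C(C)C)cc1 | intermediate
3 | (4R)-4-benzyl-1,3-oxazolidin-2-one | O=C1N[C@H](Cc2ccccc2)CO1 | starting material
4 | methyl 5-chloro-5-oxopentanoate | COC(=O)CCCC(=O)Cl | starting material
5 | methyl 5-[(4R)-4-benzyl-2-oxo-1,3-oxazolidin-3-yl]-5-oxopentanoate | COC(=O)CCCC(=O)N1[C@H](Cc2ccccc2)COC1=O | intermediate
6 | methyl (4S,5R)-4-{[(4R)-4-benzyl-2-oxo-1,3-oxazolidin-3-yl]carbonyl}-5-ArSi-5-(trimethylsilyloxy)pentanoate | C[Si](C)(C)O[C@@H](c1ccc(O[Si](C(C)C)(C(C)C)C(C)C)cc1)[C@@H](C(=O)N2[C@H](Cc3ccccc3)COC2=O)CCC(=O)OC | intermediate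
7 | methyl (4S,5R)-4-{[(4R)-4-benzyl-2-oxo-1,3-oxazolidin-3-yl]carbonyl}-5-hydroxy-5-ArSi-pentanoate | O[C@@H](c1ccc(O[Si](C(C)C)(C(C)C)C(C)C)cc1)[C@@H](C(=O)N2[C@H](Cc3ccccc3)COC2=O)CCC(=O)OC | intermediate
8 | (2S,3R)-3-hydroxy-2-(3-methoxy-3-oxopropyl)-3-ArSi-propanoic acid | O[C@@H](c1ccc(O[Si](C(C)C)(C(C)C)C(C)C)cc1)[C@@H](C(=O)O)CCC(=O)OC | intermediate
9 | (2R,3S)-6-oxo-2-ArSi-oxane-3-carboxylic acid | O=C1O[C@@H](c2ccc(O[Si](C(C)C)(C(C)C)C(C)C)cc2)[C@@H](C(=O)O)CC1 | intermediate
10 | (5R,6R)-5-(hydroxymethyl)-6-ArSi-oxan-2-one | O=C1O[C@@H](c2ccc(O[Si](C(C)C)(C(C)C)C(C)C)cc2)[C@@H](CO)CC1 | intermediate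
11 | [4-(dimethoxymethyl)phenoxy]triisopropylsilane | COC(OC)c1ccc(O[Si](C(C)C)(C(C)C)C(C)C)cc1 | intermediate
12 | (5R,6R)-5-{[methoxy(ArSi)methoxy]methyl}-6-ArSi-oxan-2-one (both acetal epimers) | O=C1O[C@@H](c2ccc(O[Si](C(C)C)(C(C)C)C(C)C)cc2)[C@@H](COC(OC)c2ccc(O[Si](C(C)C)(C(C)C)C(C)C)cc2)CC1 | intermediate
13 | {[(2R,3R)-3-{[methoxy(ArSi)methoxy]methyl}-2-ArSi-3,4-dihydro-2H-pyran-6-yl]oxy}trimethylsilane | C[Si](C)(C)OC=1O[C@@H](c2ccc(O[Si](C(C)C)(C(C)C)C(C)C)cc2)[C@@H](COC(OC)c2ccc(O[Si](C(C)C)(C(C)C)C(C)C)cc2)CC=1 | intermediate
14 | (E)-(ArSi-methylidene){[(2R,3R)-2-ArSi-6-(trimethylsilyloxy)-3,4-dihydro-2H-pyran-3-yl]methyl}oxonium trifluoromethanesulfonate | C[Si](C)(C)OC=1O[C@@H](c2ccc(O[Si](C(C)C)(C(C)C)C(C)C)cc2)[C@@H](C/[O+]=C/c2ccc(O[Si](C(C)C)(C(C)C)C(C)C)cc2)CC=1.[O-]S(=O)(=O)C(F)(F)F | intermediate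
15 | (1S,4R,5R,8R)-4,8-bis(ArSi)-3,7-dioxabicyclo[3.3.1]nonan-2-one | O=C1O[C@@H](c2ccc(O[Si](C(C)C)(C(C)C)C(C)C)cc2)[C@@H]2C[C@H]1[C@H](c1ccc(O[Si](C(C)C)(C(C)C)C(C)C)cc1)OC2 | intermediate
16 | (R)-[(3R,5R,6R)-5-(hydroxymethyl)-6-ArSi-oxan-3-yl](ArSi)methanol | OC[C@H]1C[C@@H]([C@@H](O)c2ccc(O[Si](C(C)C)(C(C)C)C(C)C)cc2)CO[C@H]1c1ccc(O[Si](C(C)C)(C(C)C)C(C)C)cc1 | intermediate
17 | (R)-[(3R,5S,6R)-5-(iodomethyl)-6-ArSi-oxan-3-yl](ArSi)methanol | IC[C@H]1C[C@@H]([C@@H](O)c2ccc(O[Si](C(C)C)(C(C)C)C(C)C)cc2)CO[C@H]1c1ccc(O[Si](C(C)C)(C(C)C)C(C)C)cc1 | intermediate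
18 | triethyl{(R)-[(3R,5S,6R)-5-(iodomethyl)-6-ArSi-oxan-3-yl](ArSi)methoxy}silane | IC[C@H]1C[C@@H]([C@@H](O[Si](CC)(CC)CC)c2ccc(O[Si](C(C)C)(C(C)C)C(C)C)cc2)CO[C@H]1c1ccc(O[Si](C(C)C)(C(C)C)C(C)C)cc1 | intermediate
19 | {4-[(E)-2-iodoethenyl]phenoxy}triisopropylsilane | I/C=C/c1ccc(O[Si](C(C)C)(C(C)C)C(C)C)cc1 | intermediate
20 | [(E)-2-ArSi-ethenyl]lithium | [Li]/C=C/c1ccc(O[Si](C(C)C)(C(C)C)C(C)C)cc1 | intermediate
21 | bromo[(E)-2-ArSi-ethenyl]magnesium | Br[Mg]/C=C/c1ccc(O[Si](C(C)C)(C(C)C)C(C)C)cc1 | intermediate
22 | triethyl{(R)-[(3R,5S,6R)-6-ArSi-5-[(E)-3-ArSi-prop-2-en-1-yl]oxan-3-yl](ArSi)methoxy}silane | CC(C)[Si](C(C)C)(C(C)C)Oc1ccc(/C=C/C[C@H]2C[C@@H]([C@@H](O[Si](CC)(CC)CC)c3ccc(O[Si](C(C)C)(C(C)C)C(C)C)cc3)CO[C@H]2c2ccc(O[Si](C(C)C)(C(C)C)C(C)C)cc2)cc1 | intermediate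
23 | 4-[(1E)-3-{(2R,3S,5R)-5-[(R)-hydroxy(4-hydroxyphenyl)methyl]-2-(4-hydroxyphenyl)oxan-3-yl}prop-1-en-1-yl]phenol | Oc1ccc(/C=C/C[C@H]2C[C@@H]([C@@H](O)c3ccc(O)cc3)CO[C@H]2c2ccc(O)cc2)cc1 | target

## Step count and least certain steps

Total step count: 14. Longest linear sequence: 11 steps (steps 1, 3, 4, 5, 7, 8, 9, 10, 11, 13, 14).

**Step 8 (key step).** The likeliest failure is intermolecular carbon–carbon bond formation or simple loss of the silyl group from the ketene acetal instead of ring closure. Closure needs the lactone conformer with the arm axial and passes through a bicyclic transition state, and ionisation can also expel the primary alkoxy group instead of methoxide. The fallback closes the same bicycle through O1–C2 instead of C2–C3. It sets out from 10, which is silylated (Et3SiCl, imidazole) to (5R,6R)-5-[(triethylsilyloxy)methyl]-6-ArSi-oxan-2-one F1. The lithium enolate of F1 (LiN(i-Pr)2, THF, −78 °C) adds to aldehyde 2 to give the β-hydroxy lactone F2 as a mixture at both new centres. Dess–Martin periodinane oxidises F2 to the β-keto lactone F3, whose α-carbon equilibrates through the enol. Et3SiH with catalytic BiBr3 in MeCN then effects reductive etherification: the silyl ether oxygen condenses on the aryl ketone of the cis epimer, and the cyclic oxocarbenium ion takes hydride axially on the open face, which places the aryl group equatorial. The sequence comes back to the route at 15.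

**Step 7.** Over-exchange to the bis-alkoxy acetal, hydrolysis of the mixed acetal on silica, and slow acid-catalysed migration of the lactone to the free primary oxygen are the likely losses, because the reaction is an equilibrium run under acid. The fallback replaces the equilibrium by an irreversible alkylation under base. It sets out from 11, which with acetyl chloride gives the α-chloro ether [4-(chloro(methoxy)methyl)phenoxy]triisopropylsilane F4; this is used in the same flask with 10 and i-Pr2NEt in CH2Cl2 at −78 °C and comes back to the route at 12.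

**Step 4.** Partial cleavage of the aryl silyl ether by hydroperoxide or hydroxide is the main danger, since phenolic silyl ethers are base-labile even when hindered. The fallback removes the auxiliary reductively. It sets out from 7, which is lactonised (PPTS, PhMe, 60 °C) to the imide lactone (4R)-4-benzyl-3-{[(2R,3S)-6-oxo-2-ArSi-oxan-3-yl]carbonyl}-1,3-oxazolidin-2-one F5. LiBH4 (1 equiv) with MeOH (1 equiv) in THF at −20 °C reduces the exocyclic imide carbonyl faster than the lactone, and a cold acetic acid quench keeps the alkoxide from lingering. It comes back to the route at 10 and bypasses 9, at the price of the acyl-migration risk that the main route avoids.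

**Step 10.** Activation of the benzylic hydroxyl, or closure of the 1,5-diol to a cyclic ether through the alkoxyphosphonium ion, may compete with iodide displacement, because the benzylic position ionises easily and the two arms are cis. The fallback uses a sulfonate, which discriminates by steric demand and does not activate the benzylic oxygen. It sets out from 16, which with TsCl in pyridine at 0 °C gives the primary tosylate F6; Et3SiOTf and 2,6-lutidine give its triethylsilyl ether F7, and NaI in acetone displaces the tosylate. It comes back to the route at 18.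

**Step 13.** Elimination to an exocyclic alkene or reduction of the iodide may outrun coupling, because the iodide is β-branched and alkylcopper intermediates decompose on warming; erosion of alkene geometry in the organometallic is a lesser risk. The fallback reverses the polarity of the partners. It sets out from 18, which with zinc dust and LiCl in THF gives the alkylzinc iodide F8; Negishi coupling with 19 under Pd(PPh3)4 (zerovalent palladium) proceeds with retention at the alkenyl iodide and comes back to the route at 22.

## Further compounds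

F1 | step 8 | (5R,6R)-5-[(triethylsilyloxy)methyl]-6-ArSi-oxan-2-one | O=C1O[C@@H](c2ccc(O[Si](C(C)C)(C(C)C)C(C)C)cc2)[C@@H](CO[Si](CC)(CC)CC)CC1
F2 | step 8 | (5R,6R)-3-[hydroxy(ArSi)methyl]-5-[(triethylsilyloxy)methyl]-6-ArSi-oxan-2-one (epimers at C3 and at the carbinol carbon) | O=C1O[C@@H](c2ccc(O[Si](C(C)C)(C(C)C)C(C)C)cc2)[C@@H](CO[Si](CC)(CC)CC)CC1C(O)c1ccc(O[Si](C(C)C)(C(C)C)C(C)C)cc1
F3 | step 8 | (5R,6R)-5-[(triethylsilyloxy)methyl]-3-[4-(triisopropylsilyloxy)benzoyl]-6-ArSi-oxan-2-one (C3 epimers) | O=C1O[C@@H](c2ccc(O[Si](C(C)C)(C(C)C)C(C)C)cc2)[C@@H](CO[Si](CC)(CC)CC)CC1C(=O)c1ccc(O[Si](C(C)C)(C(C)C)C(C)C)cc1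
F4 | step 7 | [4-(chloro(methoxy)methyl)phenoxy]triisopropylsilane | COC(Cl)c1ccc(O[Si](C(C)C)(C(C)C)C(C)C)cc1
F5 | step 4 | (4R)-4-benzyl-3-{[(2R,3S)-6-oxo-2-ArSi-oxan-3-yl]carbonyl}-1,3-oxazolidin-2-one | O=C1O[C@@H](c2ccc(O[Si](C(C)C)(C(C)C)C(C)C)cc2)[C@@H](C(=O)N2[C@H](Cc3ccccc3)COC2=O)CC1
F6 | step 10 | {(2R,3R,5R)-5-[(R)-hydroxy(ArSi)methyl]-2-ArSi-oxan-3-yl}methyl 4-methylbenzenesulfonate | Cc1ccc(S(=O)(=O)OC[C@H]2C[C@@H]([C@@H](O)c3ccc(O[Si](C(C)C)(C(C)C)C(C)C)cc3)CO[C@H]2c2ccc(O[Si](C(C)C)(C(C)C)C(C)C)cc2)cc1
F7 | step 10 | {(2R,3R,5R)-2-ArSi-5-[(R)-ArSi(triethylsilyloxy)methyl]oxan-3-yl}methyl 4-methylbenzenesulfonate | Cc1ccc(S(=O)(=O)OC[C@H]2C[C@@H]([C@@H](O[Si](CC)(CC)CC)c3ccc(O[Si](C(C)C)(C(C)C)C(C)C)cc3)CO[C@H]2c2ccc(O[Si](C(C)C)(C(C)C)C(C)C)cc2)cc1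
F8 | step 13 | iodo({(2R,3S,5R)-2-ArSi-5-[(R)-ArSi(triethylsilyloxy)methyl]oxan-3-yl}methyl)zinc | I[Zn]C[C@H]1C[C@@H]([C@@H](O[Si](CC)(CC)CC)c2ccc(O[Si](C(C)C)(C(C)C)C(C)C)cc2)CO[C@H]1c1ccc(O[Si](C(C)C)(C(C)C)C(C)C)cc1
A1 | alternative 1 | 1,5-bis[(4R)-4-benzyl-2-oxo-1,3-oxazolidin-3-yl]pentane-1,5-dione | O=C(CCCC(=O)N1[C@H](Cc2ccccc2)COC1=O)N1[C@H](Cc2ccccc2)COC1=O
A2 | alternative 1 | (2S,4S)-1,5-bis[(4R)-4-benzyl-2-oxo-1,3-oxazolidin-3-yl]-2,4-bis[(R)-hydroxy(ArSi)methyl]pentane-1,5-dione | O=C(N1[C@H](Cc2ccccc2)COC1=O)[C@H]([C@@H](O)c1ccc(O[Si](C(C)C)(C(C)C)C(C)C)cc1)C[C@@H]([C@@H](O)c1ccc(O[Si](C(C)C)(C(C)C)C(C)C)cc1)C(=O)N1[C@H](Cc2ccccc2)COC1=O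
A3 | alternative 2 | tert-butyl{[(3Z,5E)-5-[(benzyloxy)methyl]-6-methoxy-4-(triethylsilyloxy)hexa-3,5-dien-1-yl]oxy}dimethylsilane | CO/C=C(COCc1ccccc1)/C(O[Si](CC)(CC)CC)=C/CCO[Si](C)(C)C(C)(C)C
A4 | alternative 2 | (2R,3R)-5-[(benzyloxy)methyl]-3-[2-(tert-butyldimethylsilyloxy)ethyl]-2-ArSi-2,3-dihydro-4H-pyran-4-one | O=C1C(COCc2ccccc2)=CO[C@@H](c2ccc(O[Si](C(C)C)(C(C)C)C(C)C)cc2)[C@H]1CCO[Si](C)(C)C(C)(C)C
A5 | alternative 3 | (S)-(ArSi){4-[(triisopropylsilyloxy)methyl]furan-2-yl}methanol | O[C@H](c1cc(CO[Si](C(C)C)(C(C)C)C(C)C)co1)c1ccc(O[Si](C(C)C)(C(C)C)C(C)C)cc1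
A6 | alternative 3 | (2S)-6-hydroxy-2-ArSi-5-[(triisopropylsilyloxy)methyl]-2H-pyran-3(6H)-one (C6 anomers) | O=C1C=C(CO[Si](C(C)C)(C(C)C)C(C)C)C(O)O[C@H]1c1ccc(O[Si](C(C)C)(C(C)C)C(C)C)cc1
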